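**Compound abbreviations used in names.** Bic(6R) = (4R,4aR,6R,7R,7aS)-2,4,7-trimethyloctahydro-1H-cyclopenta[c]pyridin-6-yl; Bic(6S) = its (4R,4aR,6S,7R,7aS) epimer. Ar = 4-acetoxy-3-methoxyphenyl. Cyclobutane numbering: C1 = carboxylate carbon cis to both aryl groups, C2 and C4 = aryl-bearing carbons, C3 = carboxylate carbon trans to both aryl groups.

## Analysis of the target

The target (22) is a fully substituted cyclobutane C1–C4 with carboxylates on C1 and C3 and 4-hydroxy-3-methoxyphenyl groups on C2 and C4; each carboxylate is esterified with a cis-fused 2,4,7-trimethyloctahydrocyclopenta[c]pyridin-6-ol. Read from the SMILES, the two aryl groups are cis to each other, the C1 carboxylate is cis to both and the C3 carboxylate is trans to both (1α,2α,3β,4α). This is not the centrosymmetric head-to-tail pattern (aryl groups trans) that dimerisation of two E-cinnamates gives; formally it is the head-to-tail adduct of one Z- and one E-feruloyl unit. The ring core alone has a mirror plane through C1 and C3, so its four stereocentres are a problem of relative configuration only. The two carboxylates are nevertheless different positions and carry different alcohols: both bicyclic units are (4R,4aR,7R,7aS), but the C1 ester is 6R and the C3 ester is 6S. Each unit has five contiguous stereocentres: cis ring fusion, C4 methyl cis to H-4a, C7 methyl trans to the C7a–C1 bond, and O6 trans (6R) or cis (6S) to the C7 methyl. Sensitive points are C1–H (α to an ester; epimerisation to the all-trans ring is downhill, so base must be avoided once the ring exists), the oxidisable guaiacol phenols, two basic tertiary amines and two hindered secondary-alkyl esters. The difficulty is threefold: a cis-diaryl ring that cinnamate photodimerisation does not give, two carboxylates that must be told apart with the more hindered one carrying a specific epimer, and fourteen stereocentres in all.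

## Retrosynthetic reasoning

22 is traced back to its bis-acetate 21. Only the two aryl O–acetyl bonds are cut; aryl acetates can be removed by aminolysis without touching the alkyl esters or C1–H, and they make the aryl groups less electron-rich for the steps before.

21 is traced back to pyrrolidine 17 by inserting an NH into the C1–C2 bond of the cyclobutane. This bond joins the carboxylate carbon that is cis to both aryl groups to an aryl-bearing carbon. With nitrogen there, the four-membered ring becomes a 3,5-diaryl-pyrrolidine-2,4-dicarboxylate (pyrrolidine C2, C3, C4, C5 = cyclobutane C1, C4, C3, C2). The forward reaction has to excise the nitrogen and join the two α-carbons with retention. Because C2 and C4 of the cyclobutane carry identical aryl groups, the two exo pyrrolidines with mirror-image ring cores contract to the same 21.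

17 is cut at C2–C3 and C4–C5 into imine 14 and cinnamate 16, a [3+2] azomethine ylide cycloaddition. This is where the target's features pay off. The two ester groups arrive on two different components, so the carboxylates are differentiated from the start and the hindered C1 carboxylate is never esterified on the ring. The E alkene of 16 gives the 3,4-trans relation, the W-shaped metallo-ylide gives 2,5-cis, and exo approach puts the C3 aryl cis to C2 and C5 substituents. Only exo/endo selectivity is required; facial selectivity is irrelevant.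

14 is cut at the C=N bond into glycinate salt 12 and aldehyde 13; 12 comes from 11, which is cut at the ester C–O bond into alcohol 9 and acid 10 (acylation, retention at C6). 16 is cut at the ester O–C6 bond into the same alcohol 9 and acid 15 (Mitsunobu, inversion at C6). The epimeric relation of the two bicyclic units is thus used, not fought: one alcohol serves twice.

9 is traced back to keto carbamate 8. One hydride reduction sets C6 (attack on the convex face) and turns the carbamate into the N-methyl group.

8 is traced back through 7 to enone 6. Hydrogenation of the C7=C7a bond from the face of H-4a sets the cis ring fusion, and equilibration at C7 puts the methyl trans to the C7a–C1 bond.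

6 is cut at C4a–C7a, C5–C6 and C6–C7 into enyne 5 (carbonylative [2+2+1] cyclisation). Both rings are closed in one step and C4a is set from C4.

5 is cut at the C4–methyl bond to allylic bromide 4 (enantioselective SN2′ methylation sets C4); 4 comes from carbamate 2 and dibromide 3, and 2 from amine salt 1.

## Alternatives that were turned down

Alternative 1: (textbook) Cut both ester C–O bonds last and make the cyclobutane diacid by solid-state [2+2] photodimerisation of crystalline 15, giving diacid A1, followed by two esterifications. Turned down because topochemical head-to-tail dimerisation of an E-cinnamic acid joins two E alkenes across an inversion centre, so A1 has trans aryl groups (1α,2α,3β,4β). The target needs them cis, and no enolisation can invert an aryl-bearing carbon. Even with the right diacid, the two carboxyls would have to be told apart and the hindered, epimerisable one esterified with a secondary alcohol.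

Alternative 2: (crossed photocycloaddition) Cut C1–C4 and C2–C3 into two cinnamates, 16 and the Z-configured ester A2, and join them head-to-tail by irradiation. Turned down because excited cinnamates mainly undergo E/Z isomerisation, which scrambles the geometry that encodes the stereochemistry. Homo- and cross-pairings, head-to-head versus head-to-tail and syn versus anti give more than ten possible cyclobutanes, and sensitised closure through a triplet 1,4-diradical favours head-to-head products. Nothing in the substrates enforces the one pairing needed, and the loss would fall on two advanced esters.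

Alternative 3: (directed C–H arylation) Cut both C–aryl bonds: a trans-cyclobutane-1,3-dicarboxylate whose C1 carboxyl is an 8-aminoquinoline amide is arylated twice, cis to the amide, to give A3, which has the right relative configuration. Turned down because the directing amide then sits between two cis aryl groups; its cleavage needs N-activation and strongly nucleophilic or acidic conditions, under which C1 is expected to epimerise to the all-trans series. The most hindered carboxyl would still have to be esterified afterwards and the C3 ester exchanged, at least six operations after the key step against one here.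

Key step: step 12

Assumption 1: (S,S)-Taniaphos is taken to give the R-configured SN2′ product 5 in step 3; if the sense is the opposite, the commercial (R,R)-ligand is used and nothing else changes.

Assumption 2: 17 is written with the (2R,3R,4S,5S) ring; the facial sense of step 11 is immaterial, since the diastereomer with all four ring centres inverted contracts to the same 21.

## Steps

**Step 1**
Reactants: 1 but-2-yn-1-amine hydrochloride
Product: 2 methyl N-(but-2-yn-1-yl)carbamate
Conditions: ClCO2Me (1.1 equiv), Et3N (2.2 equiv), CH2Cl2, 0 °C to rt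
Reagents that add atoms: methyl chloroformate, COC(=O)Cl
Why: N-acylation of a primary amine; the methyl carbamate is a tether compatible with the cobalt-mediated cyclisation and a latent N-methyl group.

**Step 2**
Reactants: 2 methyl N-(but-2-yn-1-yl)carbamate; 3 (E)-1,4-dibromobut-2-ene (3 equiv)
Product: 4 methyl N-[(E)-4-bromobut-2-en-1-yl]-N-(but-2-yn-1-yl)carbamate
Conditions: NaH (1.1 equiv), DMF, 0 °C; then added to 3 in DMF, 0 °C to rt
Reagents that add atoms: none
Why: SN2 alkylation of the carbamate anion at an allylic bromide; excess dibromide and inverse addition should suppress double alkylation, and the E geometry is kept.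

**Step 3**
Reactants: 4 methyl N-[(E)-4-bromobut-2-en-1-yl]-N-(but-2-yn-1-yl)carbamate
Product: 5 methyl N-(but-2-yn-1-yl)-N-[(2R)-2-methylbut-3-en-1-yl]carbamate
Conditions: CuBr·SMe2 (3 mol %), (S,S)-Taniaphos (3.5 mol %), MeMgBr (1.2 equiv, slow addition), CH2Cl2, −75 °C
Reagents that add atoms: methylmagnesium bromide, C[Mg]Br
Why: Copper-catalysed asymmetric allylic alkylation (SN2′) of an E-allylic bromide carrying a protected nitrogen, a substrate class on which this catalyst gives the branched product; the ligand sets C4 (later 4R), and the carbamate should be inert to the Grignard reagent at this temperature.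

**Step 4**
Reactants: 5 methyl N-(but-2-yn-1-yl)-N-[(2R)-2-methylbut-3-en-1-yl]carbamate
Product: 6 methyl (4R,4aR)-4,7-dimethyl-6-oxo-3,4,4a,5-tetrahydro-1H-cyclopenta[c]pyridine-2(6H)-carboxylate
Conditions: Co2(CO)8 (10 mol %), tetramethylthiourea (60 mol %), CO (1 atm), toluene, 70 °C
Reagents that add atoms: carbon monoxide, [C-]#[O+]
Why: Intramolecular Pauson–Khand reaction of a carbamate-tethered 1,7-enyne; alkene insertion through a chair-like arrangement with the C4 methyl equatorial should put the methyl cis to H-4a (trans to C5), which sets C4a.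

**Step 5**
Reactants: 6 methyl (4R,4aR)-4,7-dimethyl-6-oxo-3,4,4a,5-tetrahydro-1H-cyclopenta[c]pyridine-2(6H)-carboxylate
Product: 8 methyl (4R,4aR,7R,7aS)-4,7-dimethyl-6-oxooctahydro-2H-cyclopenta[c]pyridine-2-carboxylate, via cis-fused 7S-epimeric ketone 7 (not isolated)
Conditions: H2 (4 atm), Pd/C (10 wt % palladium on carbon), EtOAc, rt; filter; then NaOMe (0.2 equiv), MeOH, rt
Reagents that add atoms: none
Why: Heterogeneous syn hydrogenation of the tetrasubstituted enone from the face of H-4a should give the cis ring fusion (7aS) with the C7 methyl on the concave face (7); base equilibration through the enolate then moves the methyl trans to the C7a–C1 bond, the more stable 2,3-trans cyclopentanone (7R).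

**Step 6**
Reactants: 8 methyl (4R,4aR,7R,7aS)-4,7-dimethyl-6-oxooctahydro-2H-cyclopenta[c]pyridine-2-carboxylate
Product: 9 (4R,4aR,6R,7R,7aS)-2,4,7-trimethyloctahydro-1H-cyclopenta[c]pyridin-6-ol
Conditions: LiAlH4 (4 equiv), THF, −78 °C to 0 °C, then reflux; Fieser work-up
Reagents that add atoms: none
Why: Hydride reduction of the ketone at low temperature, then of the carbamate to N-methyl at reflux; the concave face is screened by C1 and C4 of the piperidine ring, and small hydrides add cis to an α-methyl on cyclopentanones, so attack from the convex face should give the 6R alcohol (OH trans to the C7 methyl).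

**Step 7**
Reactants: 9 (4R,4aR,6R,7R,7aS)-2,4,7-trimethyloctahydro-1H-cyclopenta[c]pyridin-6-ol; 10 N-(tert-butoxycarbonyl)glycine
Product: 11 Bic(6R) N-(tert-butoxycarbonyl)glycinate
Conditions: DCC (1.2 equiv), DMAP (0.2 equiv), CH2Cl2, 0 °C to rt
Reagents that add atoms: none
Why: Steglich esterification with an unhindered acid; the C6–O bond is not touched, so 6R is retained.

**Step 8**
Reactants: 11 Bic(6R) N-(tert-butoxycarbonyl)glycinate
Product: 12 Bic(6R) glycinate bis(hydrochloride)
Conditions: HCl (4 M in 1,4-dioxane), CH2Cl2, 0 °C to rt; evaporate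
Reagents that add atoms: hydrogen chloride, Cl
Why: Acidolysis of the tert-butyl carbamate; the ester and the ring stereocentres should be stable to anhydrous acid, and the salt is stored without self-condensation.

**Step 9**
Reactants: 12 Bic(6R) glycinate bis(hydrochloride); 13 4-formyl-2-methoxyphenyl acetate
Product: 14 Bic(6R) N-[(E)-(4-acetoxy-3-methoxyphenyl)methylidene]glycinate
Conditions: Et3N (2.0 equiv), MgSO4, CH2Cl2, 0 °C to rt; filter, cold aq NaHCO3 wash, concentrate; used crude
Reagents that add atoms: none
Why: Imine condensation of a glycine ester with an activated aromatic aldehyde, which should outrun acetyl transfer from the aryl acetate to the amine; the E imine is the stable isomer.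

**Step 10**
Reactants: 9 (4R,4aR,6R,7R,7aS)-2,4,7-trimethyloctahydro-1H-cyclopenta[c]pyridin-6-ol; 15 (E)-3-(4-acetoxy-3-methoxyphenyl)prop-2-enoic acid
Product: 16 Bic(6S) (E)-3-(4-acetoxy-3-methoxyphenyl)prop-2-enoate
Conditions: PPh3 (1.5 equiv), DIAD (1.5 equiv), THF, 0 °C to rt
Reagents that add atoms: none
Why: Mitsunobu esterification; the carboxylate displaces the activated concave-face oxygen from the open convex face with inversion, which sets 6S, and the alkene geometry is not affected.

**Step 11**
Reactants: 14 Bic(6R) N-[(E)-(4-acetoxy-3-methoxyphenyl)methylidene]glycinate; 16 Bic(6S) (E)-3-(4-acetoxy-3-methoxyphenyl)prop-2-enoate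
Product: 17 2-Bic(6R) 4-Bic(6S) (2R,3R,4S,5S)-3,5-bis(4-acetoxy-3-methoxyphenyl)pyrrolidine-2,4-dicarboxylate
Conditions: Cu(CH3CN)4PF6 (5 mol %), (R)-DTBM-SEGPHOS (5.5 mol %), Et3N (20 mol %), THF, −20 °C to rt
Reagents that add atoms: none
Why: Catalytic [3+2] cycloaddition of an N,O-chelated azomethine ylide with an acrylate-type dipolarophile, with monovalent copper and a bulky bisphosphine, the catalyst class with an exo preference that grows with the size of the dipolarophile ester. The W-shaped ylide gives 2,5-cis, the E alkene gives 3,4-trans, and exo approach puts the C4 ester trans to the C5 aryl and the C3 aryl cis to the C2 and C5 substituents; the acetoxy groups keep the cinnamate electrophilic enough.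

**Step 12**
Reactants: 17 2-Bic(6R) 4-Bic(6S) (2R,3R,4S,5S)-3,5-bis(4-acetoxy-3-methoxyphenyl)pyrrolidine-2,4-dicarboxylate
Product: 21 1-Bic(6R) 3-Bic(6S) (1α,2α,3β,4α)-2,4-bis(4-acetoxy-3-methoxyphenyl)cyclobutane-1,3-dicarboxylate, via N-amidated pyrrolidine adduct 18 (not isolated), via isodiazene 19 (not isolated), via 1,4-diradical 20 (not isolated)
Conditions: CF3CO2H (2.0 equiv), THF/MeCN (1:1), 0 °C; then N-(benzyloxy)-N-(pivaloyloxy)-4-(trifluoromethyl)benzamide (1.5 equiv), 45 °C; aq NaHCO3 work-up
Reagents that add atoms: none
Why: Nitrogen deletion of a secondary amine: the pyrrolidine N–H attacks the amide nitrogen of the anomeric amide with loss of pivalate (18); migration of the benzyloxy group from nitrogen to the acyl carbon expels benzyl 4-(trifluoromethyl)benzoate and leaves the 1,1-diazene 19, which loses N2 to the singlet 1,4-diradical 20 (benzylic at former C5, α-ester at former C2). The four-membered ring closes by radical–radical combination of these two carbons, a net 5-to-4 ring contraction that forms the C1–C2 bond of the cyclobutane. The closest known reaction types are the anomeric-amide deletion of benzylic secondary amines and the stereoretentive contraction of 5-aryl-pyrrolidine-2-carboxylates to cyclobutanes through 1,1-diazenes. Former C3 and C4 are not touched; the cis relation of the C2 ester and C5 aryl should be remembered because the diradical is born in the ring-shaped conformation and combines faster than rotation about C2–C3 or C4–C5. The step needs N–H selectivity over the two tertiary amines: these are masked as ammonium salts (the α-amino ester nitrogen is several pKa units less basic and stays free) and, lacking N–H, cannot form a diazene. It also needs combination to win over cleavage of the central C3–C4 bond to two cinnamates; both radical centres being stabilised and held gauche favours closure.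

**Step 13**
Reactants: 21 1-Bic(6R) 3-Bic(6S) (1α,2α,3β,4α)-2,4-bis(4-acetoxy-3-methoxyphenyl)cyclobutane-1,3-dicarboxylate
Product: 22 1-Bic(6R) 3-Bic(6S) (1α,2α,3β,4α)-2,4-bis(4-hydroxy-3-methoxyphenyl)cyclobutane-1,3-dicarboxylate (target)
Conditions: N2H4·H2O (2.5 equiv), THF/MeOH, 0 °C
Reagents that add atoms: none
Why: Chemoselective hydrazinolysis of the two aryl acetates; hindered secondary-alkyl esters should not react at 0 °C and the medium is not basic enough to enolise C1.

## Compound list

1 | but-2-yn-1-amine hydrochloride | CC#CCN.Cl | starting material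
2 | methyl N-(but-2-yn-1-yl)carbamate | CC#CCNC(=O)OC | intermediate
3 | (E)-1,4-dibromobut-2-ene | BrC/C=C/CBr | starting material
4 | methyl N-[(E)-4-bromobut-2-en-1-yl]-N-(but-2-yn-1-yl)carbamate | CC#CCN(C/C=C/CBr)C(=O)OC | intermediate
5 | methyl N-(but-2-yn-1-yl)-N-[(2R)-2-methylbut-3-en-1-yl]carbamate | C=C[C@@H](C)CN(CC#CC)C(=O)OC | intermediate
6 | methyl (4R,4aR)-4,7-dimethyl-6-oxo-3,4,4a,5-tetrahydro-1H-cyclopenta[c]pyridine-2(6H)-carboxylate | O=C1C[C@H]2C(CN(C(=O)OC)C[C@@H]2C)=C1C | intermediate
7 | methyl (4R,4aR,7S,7aS)-4,7-dimethyl-6-oxooctahydro-2H-cyclopenta[c]pyridine-2-carboxylate | O=C1C[C@H]2[C@H](CN(C(=O)OC)C[C@@H]2C)[C@@H]1C | intermediate (not isolated)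
8 | methyl (4R,4aR,7R,7aS)-4,7-dimethyl-6-oxooctahydro-2H-cyclopenta[c]pyridine-2-carboxylate | O=C1C[C@H]2[C@H](CN(C(=O)OC)C[C@@H]2C)[C@H]1C | intermediate
9 | (4R,4aR,6R,7R,7aS)-2,4,7-trimethyloctahydro-1H-cyclopenta[c]pyridin-6-ol | O[C@@H]1C[C@H]2[C@H](CN(C)C[C@@H]2C)[C@H]1C | intermediate
10 | N-(tert-butoxycarbonyl)glycine | CC(C)(C)OC(=O)NCC(=O)O | starting material
11 | Bic(6R) N-(tert-butoxycarbonyl)glycinate | CC(C)(C)OC(=O)NCC(=O)O[C@@H]1C[C@H]2[C@H](CN(C)C[C@@H]2C)[C@H]1C | intermediate
12 | Bic(6R) glycinate bis(hydrochloride) | NCC(=O)O[C@@H]1C[C@H]2[C@H](CN(C)C[C@@H]2C)[C@H]1C.Cl.Cl | intermediate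
13 | 4-formyl-2-methoxyphenyl acetate | COc1cc(C=O)ccc1OC(C)=O | starting material
14 | Bic(6R) N-[(E)-(4-acetoxy-3-methoxyphenyl)methylidene]glycinate | COc1cc(/C=N/CC(=O)O[C@@H]2C[C@H]3[C@H](CN(C)C[C@@H]3C)[C@H]2C)ccc1OC(C)=O | intermediate
15 | (E)-3-(4-acetoxy-3-methoxyphenyl)prop-2-enoic acid | COc1cc(/C=C/C(=O)O)ccc1OC(C)=O | starting material
16 | Bic(6S) (E)-3-(4-acetoxy-3-methoxyphenyl)prop-2-enoate | COc1cc(/C=C/C(=O)O[C@H]2C[C@H]3[C@H](CN(C)C[C@@H]3C)[C@H]2C)ccc1OC(C)=O | intermediate
17 | 2-Bic(6R) 4-Bic(6S) (2R,3R,4S,5S)-3,5-bis(4-acetoxy-3-methoxyphenyl)pyrrolidine-2,4-dicarboxylate | COc1cc([C@H]2N[C@@H](C(=O)O[C@@H]3C[C@H]4[C@H](CN(C)C[C@@H]4C)[C@H]3C)[C@@H](c3ccc(OC(C)=O)c(OC)c3)[C@@H]2C(=O)O[C@H]2C[C@H]3[C@H](CN(C)C[C@@H]3C)[C@H]2C)ccc1OC(C)=O | intermediate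
18 | 17 carrying N(OCH2Ph)C(=O)C6H4-4-CF3 on the ring nitrogen | COc1cc([C@H]2N(N(OCc3ccccc3)C(=O)c3ccc(cc3)C(F)(F)F)[C@@H](C(=O)O[C@@H]3C[C@H]4[C@H](CN(C)C[C@@H]4C)[C@H]3C)[C@@H](c3ccc(OC(C)=O)c(OC)c3)[C@@H]2C(=O)O[C@H]2C[C@H]3[C@H](CN(C)C[C@@H]3C)[C@H]2C)ccc1OC(C)=O | intermediate (not isolated)
19 | 1,1-diazene (isodiazene) of 17 | COc1cc([C@H]2[N+](=[N-])[C@@H](C(=O)O[C@@H]3C[C@H]4[C@H](CN(C)C[C@@H]4C)[C@H]3C)[C@@H](c3ccc(OC(C)=O)c(OC)c3)[C@@H]2C(=O)O[C@H]2C[C@H]3[C@H](CN(C)C[C@@H]3C)[C@H]2C)ccc1OC(C)=O | intermediate (not isolated)
20 | 1,4-diradical after loss of N2 (radical centres at the former C5 and C2) | COc1cc([CH][C@@H](C(=O)O[C@H]2C[C@H]3[C@H](CN(C)C[C@@H]3C)[C@H]2C)[C@H](c2ccc(OC(C)=O)c(OC)c2)[CH]C(=O)O[C@@H]2C[C@H]3[C@H](CN(C)C[C@@H]3C)[C@H]2C)ccc1OC(C)=O | intermediate (not isolated)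
21 | 1-Bic(6R) 3-Bic(6S) (1α,2α,3β,4α)-2,4-bis(4-acetoxy-3-methoxyphenyl)cyclobutane-1,3-dicarboxylate | COc1cc([C@@H]2[C@@H](C(=O)O[C@H]3C[C@H]4[C@H](CN(C)C[C@@H]4C)[C@H]3C)[C@H](c3ccc(OC(C)=O)c(OC)c3)[C@@H]2C(=O)O[C@@H]2C[C@H]3[C@H](CN(C)C[C@@H]3C)[C@H]2C)ccc1OC(C)=O | intermediate
22 | 1-Bic(6R) 3-Bic(6S) (1α,2α,3β,4α)-2,4-bis(4-hydroxy-3-methoxyphenyl)cyclobutane-1,3-dicarboxylate | COc1cc([C@@H]2[C@@H](C(=O)O[C@H]3C[C@H]4[C@H](CN(C)C[C@@H]4C)[C@H]3C)[C@H](c3ccc(O)c(OC)c3)[C@@H]2C(=O)O[C@@H]2C[C@H]3[C@H](CN(C)C[C@@H]3C)[C@H]2C)ccc1O | target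

## Step count and risk

Total: 13 steps. Longest linear sequence: 12 steps (steps 1–9, 11, 12, 13); the cinnamate branch (step 10) joins at step 11.

**Step 12 (key step).** Three processes may intervene. The diradical may cleave its central C–C bond to two cinnamate esters instead of combining. Bond rotation before combination would put the C1 ester trans (all-trans ring). The two tertiary amines may consume the reagent unproductively, or the diazene may tautomerise to a cyclic hydrazone. Fallback, from 17 back to 21: nitrosation with tert-butyl nitrite in CH2Cl2, which only the secondary N–H can undergo, should give the N-nitrosopyrrolidine F1. Zinc dust in AcOH at 0 °C reduces it to the 1-aminopyrrolidine F2. Oxidation of F2 with yellow HgO in CH2Cl2 at 0 °C generates the same diazene 19 under neutral conditions free of electrophilic nitrogen reagents, and 19 goes on to 21.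

**Step 11.** Poor exo/endo selectivity, sluggish addition to the β-aryl acrylate, or Michael addition without ring closure may occur. Fallback, from 16 back to 17: sensitised photoisomerisation (thioxanthone, 365 nm, MeCN) and chromatographic separation give the Z-cinnamate F3 (E isomer recycled). Reliable endo cycloaddition of F3 with 14 (AgOAc 5 mol %, PPh3, Et3N, toluene) gives the all-cis pyrrolidine F4. Its C4 ester is clamped between two cis aryl groups, and brief treatment with DBU in toluene should epimerise it first, to 17; prolonged exposure would also invert C2 and must be avoided.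

**Step 4.** Slow turnover with the 1,7-enyne under catalytic conditions or insufficient diastereoselection at C4a may occur. Fallback, from 5 back to 6: zirconocene-mediated bicyclisation (Cp2ZrCl2, n-BuLi 2 equiv, THF, −78 °C to rt) gives the zirconabicycle F5; its formation is reversible, so the diastereomer with the equatorial methyl should accumulate. Carbonylation (CO, 1 atm, 0 °C) and acidic work-up then give 6.

**Step 6.** Hydride delivery from the concave face would give the C6 epimer. Fallback, from 8 back to 11 and 16: the 6S alcohol F6 is then used with the two esterification modes exchanged. DCC/DMAP acylation of F6 with 15 (retention) gives 16, and Mitsunobu coupling of F6 with 10 (inversion) gives 11; no material is lost whichever face is attacked.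

## Further compounds

F1 | step 12 | 1-nitroso derivative of 17 | COc1cc([C@H]2N(N=O)[C@@H](C(=O)O[C@@H]3C[C@H]4[C@H](CN(C)C[C@@H]4C)[C@H]3C)[C@@H](c3ccc(OC(C)=O)c(OC)c3)[C@@H]2C(=O)O[C@H]2C[C@H]3[C@H](CN(C)C[C@@H]3C)[C@H]2C)ccc1OC(C)=O
F2 | step 12 | 1-amino derivative of 17 | COc1cc([C@H]2N(N)[C@@H](C(=O)O[C@@H]3C[C@H]4[C@H](CN(C)C[C@@H]4C)[C@H]3C)[C@@H](c3ccc(OC(C)=O)c(OC)c3)[C@@H]2C(=O)O[C@H]2C[C@H]3[C@H](CN(C)C[C@@H]3C)[C@H]2C)ccc1OC(C)=O
F3 | step 11 | Bic(6S) (Z)-3-(4-acetoxy-3-methoxyphenyl)prop-2-enoate | COc1cc(/C=C\C(=O)O[C@H]2C[C@H]3[C@H](CN(C)C[C@@H]3C)[C@H]2C)ccc1OC(C)=O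
F4 | step 11 | 2-Bic(6R) 4-Bic(6S) (2R,3R,4R,5S)-3,5-bis(4-acetoxy-3-methoxyphenyl)pyrrolidine-2,4-dicarboxylate (all-cis) | COc1cc([C@H]2N[C@@H](C(=O)O[C@@H]3C[C@H]4[C@H](CN(C)C[C@@H]4C)[C@H]3C)[C@@H](c3ccc(OC(C)=O)c(OC)c3)[C@H]2C(=O)O[C@H]2C[C@H]3[C@H](CN(C)C[C@@H]3C)[C@H]2C)ccc1OC(C)=O
F5 | step 4 | bis(cyclopentadienyl)zirconabicycle from 5 (Zr bonded to C5 and C7 of the later bicycle; cyclopentadienyl rings written σ-bonded) | CC1=C2CN(C(=O)OC)C[C@H](C)[C@H]2C[Zr]1(C1C=CC=C1)C1C=CC=C1
F6 | step 6 | (4R,4aR,6S,7R,7aS)-2,4,7-trimethyloctahydro-1H-cyclopenta[c]pyridin-6-ol | O[C@H]1C[C@H]2[C@H](CN(C)C[C@@H]2C)[C@H]1C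
A1 | alternative 1 | (1α,2α,3β,4β)-2,4-bis(4-acetoxy-3-methoxyphenyl)cyclobutane-1,3-dicarboxylic acid | OC(=O)[C@@H]1[C@H](c2ccc(OC(C)=O)c(OC)c2)[C@@H](C(=O)O)[C@H]1c1ccc(OC(C)=O)c(OC)c1
A2 | alternative 2 | Bic(6R) (Z)-3-(4-acetoxy-3-methoxyphenyl)prop-2-enoate | COc1cc(/C=C\C(=O)O[C@@H]2C[C@H]3[C@H](CN(C)C[C@@H]3C)[C@H]2C)ccc1OC(C)=O
A3 | alternative 3 | methyl (1α,2β,3β,4β)-2,4-bis(4-acetoxy-3-methoxyphenyl)-3-(quinolin-8-ylcarbamoyl)cyclobutane-1-carboxylate | COC(=O)[C@H]1[C@H](c2ccc(OC(C)=O)c(OC)c2)[C@H](C(=O)Nc2cccc3cccnc23)[C@@H]1c1ccc(OC(C)=O)c(OC)c1
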